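**Strategy.** The target is opened at its allylic ester C–O bond into a silylated (Z)-sinapyl alcohol and a half ester derived from (R)-mevalonolactone; the alcohol is traced back to the bond between ring carbon C4 and side-chain carbon Cα (the ring-bonded alkene carbon). Step 1 forms this bond and the Z-configured Cα=Cβ alkene together: in the benzene ring of unprotected 2,6-dimethoxyphenol 1, the C4–H para to the hydroxyl-bearing C1, whose neighbours C2 and C6 carry OCH3 and so cannot cyclise to a coumarin, adds anti across the triple bond of ethyl propiolate 2 under divalent palladium in trifluoroacetic acid. Both precursors are purchased.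

Key step: step 1

Remark: the lactone carbonyl of (R)-mevalonolactone has to become the sinapyl ester carbonyl and its C5 the free acid to give the (3R) target; the CIP label of the carbinol carbon changes along the way (R in 6 to 9, S in 11 to 13, R in 14) only because substituent priorities change, and no bond to that carbon is made or broken.

**Step 1**
Reactants: 1 2,6-dimethoxyphenol; 2 ethyl propiolate
Product: 3 ethyl (2Z)-3-(4-hydroxy-3,5-dimethoxyphenyl)prop-2-enoate (ethyl (Z)-sinapate)
Conditions: Pd(OAc)2 (2 mol%), CF3CO2H/CH2Cl2 (4:1), 0 °C, 1 in excess (2 equiv), quench when 2 is consumed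
Reagents that add atoms: none
Why: An electrophilic divalent palladium trifluoroacetate formed from Pd(OAc)2 in CF3CO2H coordinates the alkyne of 2, C4 of 1 attacks the alkyne carbon remote from the ester from the face opposite the metal in a Friedel–Crafts sense, and the resulting vinyl–palladium bond is protonated with retention, so that aryl and CO2Et end up cis. The closest known reaction type is the Fujiwara trans-hydroarylation of propiolates by electron-rich arenes, applied here to a phenol that cannot go on to a coumarin. No ring is closed and no stereocentre is formed; the only stereochemical element, the Z alkene, is fixed by the anti addition mode and is the kinetic product. The step needs attack at C4 and not at C3 or C5, which the free hydroxyl conjugated with the ring should secure as the strongest para director (C4 is also where this phenol is brominated, formylated under Duff conditions and aminomethylated), while the OCH3 groups at C2 and C6 shut off the ortho positions. It also needs the Z alkene to survive, which is served by the excess of 1, the low temperature, the short contact with acid and the absence of zerovalent palladium.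

**Step 2**
Reactants: 3 ethyl (Z)-sinapate
Product: 4 ethyl (2Z)-3-{4-[(tert-butyldimethylsilyl)oxy]-3,5-dimethoxyphenyl}prop-2-enoate
Conditions: TBSCl, imidazole, DMF, rt
Reagents that add atoms: tert-butyldimethylsilyl chloride, CC(C)(C)[Si](C)(C)Cl
Why: Imidazole-mediated silylation of a phenol is routine even between two methoxy groups, the base is too weak to isomerise the Z enoate, and the silyl ether shields the phenol from acylation in step 8 and from quinone-methide chemistry.

**Step 3**
Reactants: 4 silylated ethyl (Z)-sinapate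
Product: 5 (2Z)-3-{4-[(tert-butyldimethylsilyl)oxy]-3,5-dimethoxyphenyl}prop-2-en-1-ol
Conditions: i-Bu2AlH (2.5 equiv), CH2Cl2, −78 °C; aq. potassium sodium tartrate
Reagents that add atoms: none
Why: 1,2-Reduction of an α,β-unsaturated ester by i-Bu2AlH stops at the allylic alcohol without touching the alkene, so the Z geometry should be carried over unchanged, and the aryl silyl ether is inert.

**Step 4**
Reactants: 6 (R)-mevalonolactone
Product: 8 benzyl (3R)-3,5-dihydroxy-3-methylpentanoate, via potassium (R)-mevalonate 7 (not isolated)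
Conditions: KOH (1.05 equiv), H2O/MeOH, rt; evaporate; BnBr, DMF, rt; neutral work-up, use at once
Reagents that add atoms: potassium hydroxide, [K+].[OH-]; benzyl bromide, BrCc1ccccc1
Why: Saponification of the δ-lactone followed by SN2 O-alkylation of the carboxylate is an established way to open mevalonolactone to its esters; it leaves the carbinol carbon untouched and places a hydrogenolysable group on the carboxyl that must later carry the sinapyl ester.

**Step 5**
Reactants: 8 benzyl (R)-mevalonate
Product: 9 (3R)-5-(benzyloxy)-3-hydroxy-3-methyl-5-oxopentanoic acid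
Conditions: TEMPO (20 mol%), PhI(OAc)2 (2.2 equiv), MeCN/H2O (1:1), 0 °C to rt
Reagents that add atoms: water, O
Why: The TEMPO-catalysed oxidation with PhI(OAc)2 in aqueous acetonitrile takes a primary alcohol through the aldehyde hydrate to the acid while the tertiary alcohol and the benzyl ester are inert, and it runs near neutral pH, where ring closure back to the lactone should be slow.

**Step 6**
Reactants: 9 monobenzyl acid; 10 2-(trimethylsilyl)ethanol
Product: 11 1-benzyl 5-[2-(trimethylsilyl)ethyl] (3S)-3-hydroxy-3-methylpentanedioate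
Conditions: DIC, DMAP (cat.), CH2Cl2, 0 °C to rt
Reagents that add atoms: none
Why: In this Steglich esterification the primary alcohol 10 is acylated far faster than the tertiary hydroxyl of 9, which therefore needs no protection.

**Step 7**
Reactants: 11 benzyl silylethyl diester
Product: 12 (3S)-3-hydroxy-3-methyl-5-oxo-5-[2-(trimethylsilyl)ethoxy]pentanoic acid
Conditions: H2 (1 atm), Pd/C, EtOAc, rt
Reagents that add atoms: none
Why: Catalytic hydrogenolysis removes the benzyl ester selectively; the silylethyl ester and the tertiary alcohol are inert, and no alkene is present at this stage.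

**Step 8**
Reactants: 5 silylated (Z)-sinapyl alcohol; 12 silylethyl half ester
Product: 13 1-[(2Z)-3-{4-[(tert-butyldimethylsilyl)oxy]-3,5-dimethoxyphenyl}prop-2-en-1-yl] 5-[2-(trimethylsilyl)ethyl] (3S)-3-hydroxy-3-methylpentanedioate
Conditions: DIC, DMAP (cat.), CH2Cl2, 0 °C to rt, 12 in slight excess
Reagents that add atoms: none
Why: Steglich esterification of a primary allylic alcohol runs under near-neutral conditions that neither ionise the allylic position nor isomerise the Z alkene, and it puts the sinapyl group on the carboxyl that was the lactone carbonyl of 6, as the (3R) target requires.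

**Step 9**
Reactants: 13 fully protected diester
Product: 14 (3R)-5-{[(2Z)-3-(4-hydroxy-3,5-dimethoxyphenyl)prop-2-en-1-yl]oxy}-3-hydroxy-3-methyl-5-oxopentanoic acid (target)
Conditions: Bu4NF/AcOH (1:1, 4 equiv), DMF, 0 °C to rt; mild acidic work-up
Reagents that add atoms: none
Why: Fluoride cleaves the aryl silyl ether and triggers the β-fragmentation of the 2-(trimethylsilyl)ethyl ester with loss of ethylene in the same flask, while acetic acid keeps the phenoxide concentration low so that the allylic ester should be neither ionised nor exchanged; the stereocentre and the alkene are not involved.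

**Compound list**
1 | 2,6-dimethoxyphenol | COc1cccc(OC)c1O | starting material
2 | ethyl propiolate | C#CC(=O)OCC | starting material
3 | ethyl (2Z)-3-(4-hydroxy-3,5-dimethoxyphenyl)prop-2-enoate (ethyl (Z)-sinapate) | CCOC(=O)/C=C\c1cc(OC)c(O)c(OC)c1 | intermediate
4 | ethyl (2Z)-3-{4-[(tert-butyldimethylsilyl)oxy]-3,5-dimethoxyphenyl}prop-2-enoate | CCOC(=O)/C=C\c1cc(OC)c(O[Si](C)(C)C(C)(C)C)c(OC)c1 | intermediate
5 | (2Z)-3-{4-[(tert-butyldimethylsilyl)oxy]-3,5-dimethoxyphenyl}prop-2-en-1-ol | OC/C=C\c1cc(OC)c(O[Si](C)(C)C(C)(C)C)c(OC)c1 | intermediate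
6 | (R)-mevalonolactone, (4R)-4-hydroxy-4-methyloxan-2-one | C[C@@]1(O)CCOC(=O)C1 | starting material
7 | potassium (3R)-3,5-dihydroxy-3-methylpentanoate (potassium (R)-mevalonate, not isolated) | C[C@@](CC(=O)[O-])(O)CCO.[K+] | intermediate
8 | benzyl (3R)-3,5-dihydroxy-3-methylpentanoate | C[C@@](CC(=O)OCc1ccccc1)(O)CCO | intermediate
9 | (3R)-5-(benzyloxy)-3-hydroxy-3-methyl-5-oxopentanoic acid | C[C@@](CC(=O)OCc1ccccc1)(O)CC(=O)O | intermediate
10 | 2-(trimethylsilyl)ethanol | C[Si](C)(C)CCO | starting material
11 | 1-benzyl 5-[2-(trimethylsilyl)ethyl] (3S)-3-hydroxy-3-methylpentanedioate | C[C@@](CC(=O)OCc1ccccc1)(O)CC(=O)OCC[Si](C)(C)C | intermediate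
12 | (3S)-3-hydroxy-3-methyl-5-oxo-5-[2-(trimethylsilyl)ethoxy]pentanoic acid | C[C@@](CC(=O)O)(O)CC(=O)OCC[Si](C)(C)C | intermediate
13 | 1-[(2Z)-3-{4-[(tert-butyldimethylsilyl)oxy]-3,5-dimethoxyphenyl}prop-2-en-1-yl] 5-[2-(trimethylsilyl)ethyl] (3S)-3-hydroxy-3-methylpentanedioate | C[C@@](CC(=O)OC/C=C\c1cc(OC)c(O[Si](C)(C)C(C)(C)C)c(OC)c1)(O)CC(=O)OCC[Si](C)(C)C | intermediate
14 | (3R)-5-{[(2Z)-3-(4-hydroxy-3,5-dimethoxyphenyl)prop-2-en-1-yl]oxy}-3-hydroxy-3-methyl-5-oxopentanoic acid | COc1cc(/C=C\COC(=O)C[C@](C)(O)CC(=O)O)cc(OC)c1O | target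

**Count.** Total: 9 steps. Longest linear sequence: 6 steps (6 → 8 → 9 → 11 → 12 → 13 → 14; steps 4 to 9). The arene branch is 3 steps (steps 1 to 3) before the convergent coupling.

**Steps most likely to fail**

1. Step 1. The arene may attack through C3 or C5 instead of C4, the acid may isomerise the kinetic Z alkene to E, or a second arene may add to the new cinnamate. Fallback: setting out from 1, Duff formylation (hexamethylenetetramine, CF3CO2H, reflux, then aqueous acid) should give syringaldehyde F1. Silylation with TBSCl and imidazole in DMF then gives 4-[(tert-butyldimethylsilyl)oxy]-3,5-dimethoxybenzaldehyde F2. A Z-selective Horner–Wadsworth–Emmons olefination of the Ando type with ethyl (diphenoxyphosphoryl)acetate (NaH, THF, −78 °C) forms the Z enoate and comes back to the route at 4.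

2. Step 9. Fragmentation of the silylethyl ester may be sluggish under buffering, and if the medium turns basic the phenoxide may drive ionisation of the allylic ester or ester exchange. Fallback: setting out from 9, esterification with 3-hydroxypropanenitrile (DIC, DMAP) gives 1-benzyl 5-(2-cyanoethyl) (3R)-3-hydroxy-3-methylpentanedioate F3. Hydrogenolysis (H2, Pd/C, EtOAc) gives (3S)-5-(2-cyanoethoxy)-3-hydroxy-3-methyl-5-oxopentanoic acid F4. Steglich coupling with 5 gives 1-[(2Z)-3-{4-[(tert-butyldimethylsilyl)oxy]-3,5-dimethoxyphenyl}prop-2-en-1-yl] 5-(2-cyanoethyl) (3R)-3-hydroxy-3-methylpentanedioate F5. DBU in CH2Cl2 then removes the cyanoethyl group by E1cB loss of acrylonitrile while the phenol is still silylated, giving (3R)-5-{[(2Z)-3-{4-[(tert-butyldimethylsilyl)oxy]-3,5-dimethoxyphenyl}prop-2-en-1-yl]oxy}-3-hydroxy-3-methyl-5-oxopentanoic acid F6. A brief treatment with Bu4NF/AcOH at 0 °C frees the phenol and arrives at 14.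

3. Step 4. The δ-hydroxy benzyl ester may close back to the lactone with loss of benzyl alcohol during work-up, storage or the following oxidation. Fallback: setting out from 6 and opening it with KOH to 7 as before, TBSCl and imidazole in DMF silylate the carboxylate and the primary hydroxyl to give tert-butyldimethylsilyl (3R)-5-[(tert-butyldimethylsilyl)oxy]-3-hydroxy-3-methylpentanoate F7. K2CO3 in aqueous MeOH cleaves only the silyl ester and gives (3R)-5-[(tert-butyldimethylsilyl)oxy]-3-hydroxy-3-methylpentanoic acid F8. BnBr and K2CO3 in DMF give benzyl (3R)-5-[(tert-butyldimethylsilyl)oxy]-3-hydroxy-3-methylpentanoate F9, which cannot lactonise. Jones reagent (CrO3, H2SO4, acetone, 0 °C) cleaves the primary silyl ether and oxidises the released alcohol in the same flask, coming back to the route at 9.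

**Further compounds**
F1 | step 1 | syringaldehyde (4-hydroxy-3,5-dimethoxybenzaldehyde) | COc1cc(C=O)cc(OC)c1O
F2 | step 1 | 4-[(tert-butyldimethylsilyl)oxy]-3,5-dimethoxybenzaldehyde | COc1cc(C=O)cc(OC)c1O[Si](C)(C)C(C)(C)C
F3 | step 9 | 1-benzyl 5-(2-cyanoethyl) (3R)-3-hydroxy-3-methylpentanedioate | C[C@@](CC(=O)OCc1ccccc1)(O)CC(=O)OCCC#N
F4 | step 9 | (3S)-5-(2-cyanoethoxy)-3-hydroxy-3-methyl-5-oxopentanoic acid | C[C@@](CC(=O)O)(O)CC(=O)OCCC#N
F5 | step 9 | 1-[(2Z)-3-{4-[(tert-butyldimethylsilyl)oxy]-3,5-dimethoxyphenyl}prop-2-en-1-yl] 5-(2-cyanoethyl) (3R)-3-hydroxy-3-methylpentanedioate | C[C@@](CC(=O)OC/C=C\c1cc(OC)c(O[Si](C)(C)C(C)(C)C)c(OC)c1)(O)CC(=O)OCCC#N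
F6 | step 9 | (3R)-5-{[(2Z)-3-{4-[(tert-butyldimethylsilyl)oxy]-3,5-dimethoxyphenyl}prop-2-en-1-yl]oxy}-3-hydroxy-3-methyl-5-oxopentanoic acid | C[C@@](CC(=O)OC/C=C\c1cc(OC)c(O[Si](C)(C)C(C)(C)C)c(OC)c1)(O)CC(=O)O
F7 | step 4 | tert-butyldimethylsilyl (3R)-5-[(tert-butyldimethylsilyl)oxy]-3-hydroxy-3-methylpentanoate | C[C@@](CC(=O)O[Si](C)(C)C(C)(C)C)(O)CCO[Si](C)(C)C(C)(C)C
F8 | step 4 | (3R)-5-[(tert-butyldimethylsilyl)oxy]-3-hydroxy-3-methylpentanoic acid | C[C@@](CC(=O)O)(O)CCO[Si](C)(C)C(C)(C)C
F9 | step 4 | benzyl (3R)-5-[(tert-butyldimethylsilyl)oxy]-3-hydroxy-3-methylpentanoate | C[C@@](CC(=O)OCc1ccccc1)(O)CCO[Si](C)(C)C(C)(C)C
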